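**Retrosynthetic overview**
- The plan rests on O1 being the only link between the benzylic C2 stereocentre (carrying ring B) and C8a of ring A. Ring C is therefore opened at the O1–C8a aryl–oxygen bond, so the C2–O bond, once made, is never broken.
- The coupling precursor is a (3S)-3-aryl-1-(2-triflyloxyaryl)propane-1,3-diol with its C1 (future C4) hydroxyl masked as a TBS ether. A free alkoxide ortho to the triflate could chelate the arylpalladium, be oxidised or take over the triflyl group, so only the C3 hydroxyl is left free.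
- The C2–C3 bond (flavanone numbering) and the stereocentre come from a diisopinocampheylboron enolate aldol of the ring A acetophenone triflate with MOM-protected isovanillin, followed by TES protection, ketone reduction, TBS protection and selective TES removal.
- The ring A piece comes from 2',6'-dihydroxy-4'-methoxyacetophenone: C-prenylation at C3', MOM ether at the less hindered 6'-OH, triflate at the 2'-OH next to the prenyl group (this fixes the 8-prenyl pattern).
- Rings A and B are bought; ring C is the only ring formed (step 10). The end game is desilylation, oxidation to the C4 ketone and MOM removal.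

Key step: step 10

Remark: 2',6'-dihydroxy-4'-methoxyacetophenone (the 4'-O-methyl ether of phloroacetophenone) is taken as a purchasable starting material, which avoids a poorly selective mono-methylation.
Remark: C1 of the propane chain (later C4) is formed without control in step 7 and is oxidised in step 12; compounds 12–16 are drawn as the (1S) or (4S) epimer, and the other epimer is carried along with it.

**Step 1**
Reactants: 1 2',6'-dihydroxy-4'-methoxyacetophenone; 2 prenyl bromide (1-bromo-3-methylbut-2-ene)
Product: 3 1-[2,6-dihydroxy-4-methoxy-3-(3-methylbut-2-en-1-yl)phenyl]ethanone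
Conditions: 10% aq. KOH, 0 °C → rt (1 equiv of 2, slow addition)
Reagents that add atoms: none
Why: C-alkylation of a phloroglucinol-type phenoxide (nuclear prenylation), in which water shields the oxygen so the ambident anion reacts at the ring carbon ortho to O−; 1 is symmetric, so C3' and C5' give the same product, which is separated from O-prenyl and diprenyl side products.

**Step 2**
Reactants: 3 1-[2,6-dihydroxy-4-methoxy-3-(3-methylbut-2-en-1-yl)phenyl]ethanone
Product: 4 1-[2-hydroxy-4-methoxy-6-(methoxymethoxy)-3-(3-methylbut-2-en-1-yl)phenyl]ethanone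
Conditions: MOMCl (1.05 equiv), iPr2NEt, CH2Cl2, 0 °C → rt
Reagents that add atoms: chloromethyl methyl ether (MOMCl), COCCl
Why: Williamson-type ether formation with an α-chloro ether, expected at the 6'-OH next to H-5' because it is less hindered and less strongly chelated, whereas the 2'-OH is buttressed by the prenyl group into a hydrogen bond with the acetyl oxygen, as in the partial alkylation of 3-alkylphloroacetophenones.

**Step 3**
Reactants: 4 1-[2-hydroxy-4-methoxy-6-(methoxymethoxy)-3-(3-methylbut-2-en-1-yl)phenyl]ethanone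
Product: 5 2-acetyl-5-methoxy-3-(methoxymethoxy)-6-(3-methylbut-2-en-1-yl)phenyl trifluoromethanesulfonate
Conditions: Tf2O, pyridine, CH2Cl2, −10 °C → rt
Reagents that add atoms: trifluoromethanesulfonic anhydride (Tf2O), O=S(=O)(OS(=O)(=O)C(F)(F)F)C(F)(F)F
Why: O-sulfonylation of the chelated phenol; pyridine scavenges triflic acid, so the MOM ether and the prenyl double bond are not exposed to acid.

**Step 4**
Reactants: 6 isovanillin (3-hydroxy-4-methoxybenzaldehyde)
Product: 7 4-methoxy-3-(methoxymethoxy)benzaldehyde
Conditions: MOMCl, iPr2NEt, CH2Cl2, 0 °C → rt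
Reagents that add atoms: chloromethyl methyl ether (MOMCl), COCCl
Why: Standard MOM protection of a phenol (Williamson-type), needed because a free phenol would quench the boron enolate.

**Step 5**
Reactants: 5 2-acetyl-5-methoxy-3-(methoxymethoxy)-6-(3-methylbut-2-en-1-yl)phenyl trifluoromethanesulfonate; 7 4-methoxy-3-(methoxymethoxy)benzaldehyde
Product: 10 2-{(3S)-3-hydroxy-3-[4-methoxy-3-(methoxymethoxy)phenyl]propanoyl}-5-methoxy-3-(methoxymethoxy)-6-(3-methylbut-2-en-1-yl)phenyl trifluoromethanesulfonate, via enol diisopinocampheylborinate 8 (not isolated), via boron aldolate 9 (not isolated)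
Conditions: (+)-Ipc2BCl (from (−)-α-pinene), Et3N, Et2O, −78 → 0 °C; then 7, −78 → −20 °C; MeOH, pH 7 buffer, 30% H2O2, 0 °C
Reagents that add atoms: none
Why: Paterson boron aldol, in which Ipc2BCl/Et3N enolises the methyl ketone and the enol borinate adds to the aldehyde through a cyclic boron-bridged transition state; the isopinocampheyl groups of the (+)-reagent should direct attack to the Si face of the aldehyde and so set the (3S) carbinol by reagent control (configuration and enantiomeric purity to be checked here by Mosher esters and chiral HPLC), and the buffered peroxide work-up only cleaves the boron–carbon and boron–oxygen bonds.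

**Step 6**
Reactants: 10 (3S)-β-hydroxy ketone
Product: 11 2-{(3S)-3-[4-methoxy-3-(methoxymethoxy)phenyl]-3-(triethylsilyloxy)propanoyl}-5-methoxy-3-(methoxymethoxy)-6-(3-methylbut-2-en-1-yl)phenyl trifluoromethanesulfonate
Conditions: TESCl, imidazole, DMF, 0 °C
Reagents that add atoms: chlorotriethylsilane (TESCl), CC[Si](Cl)(CC)CC
Why: Silylation of the secondary alcohol; the TES ether blocks retro-aldol and β-elimination and can later be removed in the presence of a TBS ether.

**Step 7**
Reactants: 11 (3S)-β-triethylsilyloxy ketone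
Product: 12 2-{(1S,3S)-1-hydroxy-3-[4-methoxy-3-(methoxymethoxy)phenyl]-3-(triethylsilyloxy)propyl}-5-methoxy-3-(methoxymethoxy)-6-(3-methylbut-2-en-1-yl)phenyl trifluoromethanesulfonate (with its 1R epimer)
Conditions: NaBH4, MeOH–THF, 0 °C → rt
Reagents that add atoms: none
Why: Borohydride reduction of the aryl ketone; no control at C1 is needed because this carbon is reoxidised in step 12, and the aryl triflate, silyl ether and MOM groups are inert to NaBH4.

**Step 8**
Reactants: 12 C1 alcohol
Product: 13 2-{(1S,3S)-1-(tert-butyldimethylsilyloxy)-3-[4-methoxy-3-(methoxymethoxy)phenyl]-3-(triethylsilyloxy)propyl}-5-methoxy-3-(methoxymethoxy)-6-(3-methylbut-2-en-1-yl)phenyl trifluoromethanesulfonate (with its 1R epimer)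
Conditions: TBSOTf, 2,6-lutidine, CH2Cl2, −78 → −20 °C
Reagents that add atoms: tert-butyldimethylsilyl trifluoromethanesulfonate (TBSOTf), CC(C)(C)[Si](C)(C)OS(=O)(=O)C(F)(F)F
Why: Silylation of the hindered benzylic alcohol with a silyl triflate under non-alkoxide conditions, so that no triflyl transfer from the neighbouring aryl triflate can occur; the TBS ether masks the hydroxyl ortho to the triflate for the coupling.

**Step 9**
Reactants: 13 bis-silyl ether
Product: 14 2-{(1S,3S)-1-(tert-butyldimethylsilyloxy)-3-hydroxy-3-[4-methoxy-3-(methoxymethoxy)phenyl]propyl}-5-methoxy-3-(methoxymethoxy)-6-(3-methylbut-2-en-1-yl)phenyl trifluoromethanesulfonate (with its 1R epimer)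
Conditions: HF·pyridine, pyridine, THF, 0 °C
Reagents that add atoms: none
Why: Selective desilylation, since buffered HF·pyridine cleaves the less hindered triethylsilyl ether much faster than the tert-butyldimethylsilyl ether and is not acidic enough to ionise the p-methoxybenzylic carbinol.

**Step 10**
Reactants: 14 (3S)-carbinol aryl triflate
Product: 15 (2S,4S)-4-(tert-butyldimethylsilyloxy)-7-methoxy-2-[4-methoxy-3-(methoxymethoxy)phenyl]-5-(methoxymethoxy)-8-(3-methylbut-2-en-1-yl)chromane (with its 4R epimer)
Conditions: Pd(OAc)2 (5 mol %), 2-(di-tert-butylphosphino)-1,1'-binaphthyl (7.5 mol %), K3PO4, toluene, 80 °C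
Reagents that add atoms: none
Why: Pd(OAc)2 is reduced in situ to zerovalent palladium, which inserts into the C8a–OTf bond; the C3 hydroxyl binds the arylpalladium, is deprotonated by K3PO4, and the aryl(alkoxo)palladium species undergoes C–O reductive elimination (Buchwald–Hartwig etherification; the intramolecular coupling of aryl halides or triflates with secondary alcohols to chromans is the closest known reaction). Ring C closes as a six-membered ring through a seven-membered palladacycle, with the triflate leaving from outside the new ring (exo closure at C8a). No stereocentre is formed: only the O–H bond of the C3 carbinol is broken, so the aldol-derived (S) centre becomes C2 with retention. The step needs reductive elimination to outrun β-hydride elimination of the secondary alkoxide (which would give the C3 ketone and the hydrodetriflated arene); the bulky di-tert-butyl biaryl phosphine should secure this by keeping palladium crowded and low-coordinate. Chemoselectivity between the two oxygens is secured by the TBS ether at C1, which removes the ortho-benzylic alkoxide, and working at the diol oxidation level excludes retro-aldol and dehydration under base.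

**Step 11**
Reactants: 15 flavan-4-ol TBS ether
Product: 16 (2S,4S)-7-methoxy-2-[4-methoxy-3-(methoxymethoxy)phenyl]-5-(methoxymethoxy)-8-(3-methylbut-2-en-1-yl)chroman-4-ol (with its 4R epimer)
Conditions: TBAF, THF, 0 °C → rt
Reagents that add atoms: none
Why: Fluoride-mediated cleavage of the silyl ether; non-acidic conditions are chosen because the electron-rich flavan-4-ol ionises easily at C4.

**Step 12**
Reactants: 16 flavan-4-ol
Product: 17 (2S)-7-methoxy-2-[4-methoxy-3-(methoxymethoxy)phenyl]-5-(methoxymethoxy)-8-(3-methylbut-2-en-1-yl)chroman-4-one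
Conditions: Dess–Martin periodinane, NaHCO3, CH2Cl2, 0 °C → rt
Reagents that add atoms: none
Why: Dess–Martin oxidation of the benzylic secondary alcohol to the C4 ketone, which merges the two C4 epimers; NaHCO3 buffers the acetic acid formed and the C2 centre is not affected under these non-basic conditions.

**Step 13**
Reactants: 17 bis-MOM flavanone
Product: 18 (2S)-5-hydroxy-2-(3-hydroxy-4-methoxyphenyl)-7-methoxy-8-(3-methylbut-2-en-1-yl)chroman-4-one
Conditions: HCl (ca. 1 M), MeOH–H2O, rt → 40 °C
Reagents that add atoms: none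
Why: Acid-catalysed acetal exchange (MOM cleavage) in methanol, in which the 5-O-MOM group peri to the carbonyl is especially labile; dilute, mild acid should leave the prenyl double bond (no free ortho hydroxyl flanks it) and the pyranone ring intact, so C2 stays (S).

**Compound list**
1 | 2',6'-dihydroxy-4'-methoxyacetophenone | CC(=O)c1c(O)cc(OC)cc1O | starting material
2 | prenyl bromide | CC(C)=CCBr | starting material
3 | 1-[2,6-dihydroxy-4-methoxy-3-(3-methylbut-2-en-1-yl)phenyl]ethanone | CC(=O)c1c(O)cc(OC)c(CC=C(C)C)c1O | intermediate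
4 | 1-[2-hydroxy-4-methoxy-6-(methoxymethoxy)-3-(3-methylbut-2-en-1-yl)phenyl]ethanone | CC(=O)c1c(OCOC)cc(OC)c(CC=C(C)C)c1O | intermediate
5 | 2-acetyl-5-methoxy-3-(methoxymethoxy)-6-(3-methylbut-2-en-1-yl)phenyl trifluoromethanesulfonate | CC(=O)c1c(OCOC)cc(OC)c(CC=C(C)C)c1OS(=O)(=O)C(F)(F)F | intermediate
6 | isovanillin | COc1ccc(C=O)cc1O | starting material
7 | 4-methoxy-3-(methoxymethoxy)benzaldehyde | COc1ccc(C=O)cc1OCOC | intermediate
8 | enol diisopinocampheylborinate of 5 (Ipc from (−)-α-pinene) | C=C(OB([C@H]1C[C@H]2C[C@@H]([C@@H]1C)C2(C)C)[C@H]1C[C@H]2C[C@@H]([C@@H]1C)C2(C)C)c1c(OCOC)cc(OC)c(CC=C(C)C)c1OS(=O)(=O)C(F)(F)F | intermediate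
9 | (3S)-boron aldolate (O-diisopinocampheylboryl derivative of 10) | COc1ccc([C@@H](OB([C@H]2C[C@H]3C[C@@H]([C@@H]2C)C3(C)C)[C@H]2C[C@H]3C[C@@H]([C@@H]2C)C3(C)C)CC(=O)c2c(OCOC)cc(OC)c(CC=C(C)C)c2OS(=O)(=O)C(F)(F)F)cc1OCOC | intermediate
10 | 2-{(3S)-3-hydroxy-3-[4-methoxy-3-(methoxymethoxy)phenyl]propanoyl}-5-methoxy-3-(methoxymethoxy)-6-(3-methylbut-2-en-1-yl)phenyl trifluoromethanesulfonate | COc1ccc([C@@H](O)CC(=O)c2c(OCOC)cc(OC)c(CC=C(C)C)c2OS(=O)(=O)C(F)(F)F)cc1OCOC | intermediate
11 | (3S)-3-O-triethylsilyl ether of 10 | COc1ccc([C@@H](O[Si](CC)(CC)CC)CC(=O)c2c(OCOC)cc(OC)c(CC=C(C)C)c2OS(=O)(=O)C(F)(F)F)cc1OCOC | intermediate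
12 | (1S,3S)-1-hydroxy-3-(triethylsilyloxy)propyl aryl triflate (1S epimer drawn, 1R epimer accompanies) | COc1ccc([C@@H](O[Si](CC)(CC)CC)C[C@H](O)c2c(OCOC)cc(OC)c(CC=C(C)C)c2OS(=O)(=O)C(F)(F)F)cc1OCOC | intermediate
13 | (1S,3S)-1-(tert-butyldimethylsilyloxy)-3-(triethylsilyloxy)propyl aryl triflate (1S epimer drawn) | COc1ccc([C@@H](O[Si](CC)(CC)CC)C[C@H](O[Si](C)(C)C(C)(C)C)c2c(OCOC)cc(OC)c(CC=C(C)C)c2OS(=O)(=O)C(F)(F)F)cc1OCOC | intermediate
14 | (1S,3S)-1-(tert-butyldimethylsilyloxy)-3-hydroxy-3-arylpropyl aryl triflate, the coupling precursor (1S epimer drawn) | COc1ccc([C@@H](O)C[C@H](O[Si](C)(C)C(C)(C)C)c2c(OCOC)cc(OC)c(CC=C(C)C)c2OS(=O)(=O)C(F)(F)F)cc1OCOC | intermediate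
15 | (2S,4S)-4-(tert-butyldimethylsilyloxy)-7-methoxy-2-[4-methoxy-3-(methoxymethoxy)phenyl]-5-(methoxymethoxy)-8-(3-methylbut-2-en-1-yl)chromane (4S epimer drawn) | COc1ccc([C@@H]2C[C@H](O[Si](C)(C)C(C)(C)C)c3c(OCOC)cc(OC)c(CC=C(C)C)c3O2)cc1OCOC | intermediate
16 | (2S,4S)-7-methoxy-2-[4-methoxy-3-(methoxymethoxy)phenyl]-5-(methoxymethoxy)-8-(3-methylbut-2-en-1-yl)chroman-4-ol (4S epimer drawn) | COc1ccc([C@@H]2C[C@H](O)c3c(OCOC)cc(OC)c(CC=C(C)C)c3O2)cc1OCOC | intermediate
17 | (2S)-7-methoxy-2-[4-methoxy-3-(methoxymethoxy)phenyl]-5-(methoxymethoxy)-8-(3-methylbut-2-en-1-yl)chroman-4-one | COc1ccc([C@@H]2CC(=O)c3c(OCOC)cc(OC)c(CC=C(C)C)c3O2)cc1OCOC | intermediate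
18 | (2S)-5-hydroxy-2-(3-hydroxy-4-methoxyphenyl)-7-methoxy-8-(3-methylbut-2-en-1-yl)chroman-4-one | COc1ccc([C@@H]2CC(=O)c3c(O)cc(OC)c(CC=C(C)C)c3O2)cc1O | target

**Step count**
Total steps: 13. Longest linear sequence: 12 steps (steps 1–3 and 5–13, from 1 to 18).

**Steps most likely to fail**

Step 10 (ring closure). β-Hydride elimination from the palladium alkoxide may outrun C–O reductive elimination, the base may cleave the sulfur–oxygen bond of the hindered triflate, or the silyl group may migrate from the C1 oxygen to the C3 oxygen. In that case ring C would be built as a pyranone before ring B is attached. The fallback sets out from phenol 4 and rejoins the route at 17.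
- Condensation of 4 with N,N-dimethylformamide dimethyl acetal (toluene, 90 °C) should give the enaminone (E)-3-(dimethylamino)-1-[2-hydroxy-4-methoxy-6-(methoxymethoxy)-3-(3-methylbut-2-en-1-yl)phenyl]prop-2-en-1-one F1.
- Warming F1 in acetic acid (60 °C) should close it to 7-methoxy-5-(methoxymethoxy)-8-(3-methylbut-2-en-1-yl)-4H-chromen-4-one F2.
- Purchased 5-bromo-2-methoxyphenol would be protected (MOMCl, iPr2NEt) as 4-bromo-1-methoxy-2-(methoxymethoxy)benzene F3, then converted by bromine–lithium exchange (n-BuLi, THF, −78 °C), B(OiPr)3 and neutral aqueous work-up into [4-methoxy-3-(methoxymethoxy)phenyl]boronic acid F4.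
- Enantioselective conjugate addition of F4 to F2 (Pd(OCOCF3)2, t-BuPyOx ligand, NH4PF6, H2O, 1,2-dichloroethane, 60 °C) should give 17, which then enters step 13. The ligand antipode is chosen for the (2S) series and the assignment checked by the circular dichroism of 18.

Step 5 (aldol). Facial selectivity may be poor, since enol diisopinocampheylborinates of methyl ketones are only moderately selective and the sense of induction on this hindered aryl ketone is untested; enolisation may also be sluggish. The C3 configuration would then be reset by reduction instead of by the aldol. The fallback sets out from 14 of insufficient enantiomeric purity (or 14 made through a racemic lithium enolate aldol and the same steps 6–9) and returns to 14.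
- Dess–Martin oxidation of the C3 hydroxyl should give 2-{1-(tert-butyldimethylsilyloxy)-3-[4-methoxy-3-(methoxymethoxy)phenyl]-3-oxopropyl}-5-methoxy-3-(methoxymethoxy)-6-(3-methylbut-2-en-1-yl)phenyl trifluoromethanesulfonate F5.
- Corey–Bakshi–Shibata reduction of F5 with catecholborane and (R)-2-methyl-CBS-oxazaborolidine (toluene, −78 °C) should return (3S)-14, the aryl group acting as the large substituent. Catecholborane at this temperature should not hydroborate the trisubstituted double bond.

Step 2 (regioselective MOM ether, together with the C-prenylation of step 1). Alkylation may occur at the wrong hydroxyl or twice, and step 1 may give mainly O- and di-prenylated material. The fallback fixes the regiochemistry by carrying the prenyl group in on the oxygen that ends as the MOM ether. It sets out from 1 and rejoins the route at 4.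
- Mono-silylation of symmetric 1 (TBSCl, imidazole, DMF) should give 1-[2-(tert-butyldimethylsilyloxy)-6-hydroxy-4-methoxyphenyl]ethanone F6.
- Mitsunobu etherification with 3-methylbut-2-en-1-ol (PPh3, DIAD, THF) should give 1-[2-(tert-butyldimethylsilyloxy)-4-methoxy-6-(3-methylbut-2-en-1-yloxy)phenyl]ethanone F7.
- A Claisen–Cope (para-Claisen) rearrangement in N,N-diethylaniline at about 200 °C should move the prenyl group to the carbon para to its carrier oxygen, giving 1-[2-(tert-butyldimethylsilyloxy)-6-hydroxy-4-methoxy-3-(3-methylbut-2-en-1-yl)phenyl]ethanone F8.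
- MOM protection of the freed phenol (MOMCl, iPr2NEt) should give 1-[2-(tert-butyldimethylsilyloxy)-4-methoxy-6-(methoxymethoxy)-3-(3-methylbut-2-en-1-yl)phenyl]ethanone F9, and TBAF (THF, 0 °C) should release 4 with the free hydroxyl next to the prenyl group.

**Further compounds**
F1 | step 10 | (E)-3-(dimethylamino)-1-[2-hydroxy-4-methoxy-6-(methoxymethoxy)-3-(3-methylbut-2-en-1-yl)phenyl]prop-2-en-1-one | CN(C)/C=C/C(=O)c1c(OCOC)cc(OC)c(CC=C(C)C)c1O
F2 | step 10 | 7-methoxy-5-(methoxymethoxy)-8-(3-methylbut-2-en-1-yl)-4H-chromen-4-one | O=c1ccoc2c(CC=C(C)C)c(OC)cc(OCOC)c12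
F3 | step 10 | 4-bromo-1-methoxy-2-(methoxymethoxy)benzene | COc1ccc(Br)cc1OCOC
F4 | step 10 | [4-methoxy-3-(methoxymethoxy)phenyl]boronic acid | COc1ccc(B(O)O)cc1OCOC
F5 | step 5 | 2-{(1S)-1-(tert-butyldimethylsilyloxy)-3-[4-methoxy-3-(methoxymethoxy)phenyl]-3-oxopropyl}-5-methoxy-3-(methoxymethoxy)-6-(3-methylbut-2-en-1-yl)phenyl trifluoromethanesulfonate (1S epimer drawn) | COc1ccc(C(=O)C[C@H](O[Si](C)(C)C(C)(C)C)c2c(OCOC)cc(OC)c(CC=C(C)C)c2OS(=O)(=O)C(F)(F)F)cc1OCOC
F6 | step 2 | 1-[2-(tert-butyldimethylsilyloxy)-6-hydroxy-4-methoxyphenyl]ethanone | CC(=O)c1c(O)cc(OC)cc1O[Si](C)(C)C(C)(C)C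
F7 | step 2 | 1-[2-(tert-butyldimethylsilyloxy)-4-methoxy-6-(3-methylbut-2-en-1-yloxy)phenyl]ethanone | CC(=O)c1c(OCC=C(C)C)cc(OC)cc1O[Si](C)(C)C(C)(C)C
F8 | step 2 | 1-[2-(tert-butyldimethylsilyloxy)-6-hydroxy-4-methoxy-3-(3-methylbut-2-en-1-yl)phenyl]ethanone | CC(=O)c1c(O)cc(OC)c(CC=C(C)C)c1O[Si](C)(C)C(C)(C)C
F9 | step 2 | 1-[2-(tert-butyldimethylsilyloxy)-4-methoxy-6-(methoxymethoxy)-3-(3-methylbut-2-en-1-yl)phenyl]ethanone | CC(=O)c1c(OCOC)cc(OC)c(CC=C(C)C)c1O[Si](C)(C)C(C)(C)C
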